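**Plan**

1. Core numbering (7-oxabicyclo[4.1.0]hept-3-en-2-one): C-1 quaternary oxirane carbon, C-2 ketone, C-3 (heptenyl) and C-4 (CH2OH) enone carbons, C-5 carbinol, C-6 oxirane CH. Retrosynthetic cuts in order: silyl ethers and silylethyl ester; heptenyl–C-3 (Suzuki–Miyaura via the 3-iodo enone); the C-3=C-4 π-bond (back to a C-3 sulfoxide); then C-3–C-4 and C-1–C-6 together.
2. Feature that allows the double cut: ketone C-2 lies between two α-carbons (C-1, C-3). Oxirane carbon C-6 has the aldehyde oxidation level and is 1,3 to C-2 through C-1 (Darzens retron) and 1,5 to C-2 through C-3–C-4–C-5 (Michael retron). The carbocycle is therefore one conjugate addition plus one Darzens closure of a γ-chloro β-keto sulfoxide (C-1 to C-3) on a 2,4-bis(silyloxy)but-2-enal (C-4 to C-6 and the CH2O).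
3. Forward: the C-1 side chain is attached by dianion alkylation with a γ-bromotiglate; the enal comes from dimerisation–dehydration of silyloxyacetaldehyde; the domino step closes the carbocycle first and the oxirane second (hence cis fusion); sulfoxide pyrolysis gives the enone; iodination and coupling add the heptenyl group; fluoride unmasks diol and acid.
4. Stereochemistry: a chiral primary amine sets C-4, a temporary centre; the chair-like Darzens closure relays it to C-5, C-6 and C-1 (C-5 oxygen cis to the oxirane oxygen); C-3 and C-4 are then made planar. Both E alkenes come from tiglic acid and the E-alkenylboronic acid.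

Key step: step 7

Abbreviations: TBS = tert-butyldimethylsilyl, TMSE = 2-(trimethylsilyl)ethyl.
Remark: 4, 6 and 7 are racemic at sulfur (7 also a mixture at its chlorinated carbon) and 11–13 are mixtures at C-3 and sulfur; all these centres are erased by enolisation in step 7 or by the elimination in step 8.
Catalyst: of the two pseudoenantiomeric cinchona amines, the one whose salt delivers the (8R) adduct 11 is chosen by trial.

**Route**

Step 1
Reactants: 1 tiglic acid
Product: 2 TMSE (E)-2-methylbut-2-enoate
Conditions: 2-(trimethylsilyl)ethanol, DCC, DMAP (cat.), CH2Cl2, 0 °C to rt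
Reagents that add atoms: 2-(trimethylsilyl)ethanol, OCC[Si](C)(C)C
Why: Steglich esterification; the silylethyl ester is chosen because fluoride removes it in the last step together with the silyl ethers.

Step 2
Reactants: 2 TMSE (E)-2-methylbut-2-enoate
Product: 3 TMSE (E)-4-bromo-2-methylbut-2-enoate
Conditions: NBS, AIBN (cat.), PhCF3, 85 °C
Reagents that add atoms: N-bromosuccinimide, O=C1CCC(=O)N1Br
Why: Wohl–Ziegler radical bromination of the allylic γ-methyl group (vinylogous to the ester) with retention of the E geometry; the regioisomeric 2-(bromomethyl) ester is separated.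

Step 3
Reactants: 4 methyl phenyl sulfoxide; 5 ethyl chloroacetate
Product: 6 1-chloro-3-(phenylsulfinyl)propan-2-one
Conditions: LiN(iPr)2 (2.1 equiv), THF, −78 °C; then 5; aq. NH4Cl
Reagents that add atoms: none
Why: Claisen-type acylation of the α-sulfinyl carbanion by the ester, the second equivalent of base turning the product into its enolate so that it is not attacked again; the sulfinyl group is the activating group for ring carbon C-3 and the later leaving group.

Step 4
Reactants: 6 1-chloro-3-(phenylsulfinyl)propan-2-one; 3 TMSE (E)-4-bromo-2-methylbut-2-enoate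
Product: 7 TMSE (2E)-5-chloro-2-methyl-6-oxo-7-(phenylsulfinyl)hept-2-enoate
Conditions: LiN(iPr)2 (2.2 equiv), THF, −78 °C; then 3, −78 to −40 °C; aq. NH4Cl
Reagents that add atoms: none
Why: Alkylation of a β-keto sulfoxide 1,3-dianion, in which the later-formed and more basic chlorine-bearing carbanion attacks the primary allylic bromide by SN2 and leaves the sulfinyl-stabilised carbon free for step 7.

Step 5
Reactants: 8 (tert-butyldimethylsilyloxy)acetaldehyde (two molecules)
Product: 9 (2S,3S)-3-hydroxy-2,4-bis(TBS-oxy)butanal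
Conditions: L-proline (10 mol %), DMF, rt
Reagents that add atoms: none
Why: Proline-catalysed enamine aldol dimerisation of an α-silyloxy aldehyde, which should give the anti aldol; both stereocentres are removed in step 6, so only the constitution matters.

Step 6
Reactants: 9 (2S,3S)-3-hydroxy-2,4-bis(TBS-oxy)butanal
Product: 10 (2Z)-2,4-bis(TBS-oxy)but-2-enal
Conditions: MsCl, Et3N, CH2Cl2, −20 °C to rt
Reagents that add atoms: none
Why: Mesylation followed by E1cB elimination of the β-mesyloxy aldehyde should give the conjugated 2-silyloxy enal, whose C-2 oxygen becomes the C-5 carbinol oxygen of the ring.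

Step 7
Reactants: 7 TMSE (2E)-5-chloro-2-methyl-6-oxo-7-(phenylsulfinyl)hept-2-enoate; 10 (2Z)-2,4-bis(TBS-oxy)but-2-enal
Product: 13 sulfinyl epoxy ketone (1R,4R,5R,6R), via Michael adduct 11 (not isolated), via chlorohydrin 12 (not isolated)
Conditions: 9-amino-9-deoxy-epi-quinidine or 9-amino-9-deoxy-epi-quinine (20 mol %, the pseudoenantiomer chosen for the 8R adduct 11), PhCO2H (40 mol %), toluene, 0 °C to rt; then K2CO3, DMF, 0 °C to rt
Reagents that add atoms: none
Why: Proposed new method: the primary amine turns 10 into an α-silyloxy iminium ion, the doubly activated CH2 of 7 adds to its β-carbon (bond C-3–C-4, giving 11 after hydrolysis), the chlorine-bearing α′-carbon then adds as its enol or enolate to the aldehyde in a 6-(enolexo)-exo-trig aldol (bond C-1–C-6, giving 12), and K2CO3 closes the oxirane by 3-exo-tet displacement of chloride. The closest known reaction type is the amine-catalysed domino Michael–aldol–intramolecular SN2 annulation of γ-chloro β-keto esters with β-substituted enals to epoxycyclohexanones, not yet shown with an α-oxygenated enal, a sulfinyl ketone or a chlorinated methine carbon; a primary amine is chosen because α-branched enals condense poorly with secondary amines. C-4 is set by the catalyst, which shields one face of the iminium ion, while C-3 and sulfur are left uncontrolled because step 8 erases them. C-5 epimerises through the enamine and the aldol is reversible, so the material should drain through the chair transition state of oxirane closure with O and Cl trans-diaxial and the carbon substituents equatorial, because an axial OTBS at C-5 would clash with the axial Cl at C-1 and an axial CH2OTBS at C-4 with the axial oxygen at C-6; this puts the C-5 OTBS trans to CH2OTBS and cis to the oxirane oxygen and so fixes C-1, C-5 and C-6 from C-4. The step needs 1,4- rather than 1,2-addition (secured by iminium activation and the soft carbanion), ring closure through the chlorinated carbon and not through C-3 (only the former gives a six-membered ring), and a cis-fused oxirane (secured because the carbocycle closes before the oxirane).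

Step 8
Reactants: 13 sulfinyl epoxy ketone (1R,4R,5R,6R)
Product: 14 TMSE (2E)-2-methyl-4-[(1R,5R,6R)-2-oxo-5-(TBS-oxy)-4-[(TBS-oxy)methyl]-7-oxabicyclo[4.1.0]hept-3-en-1-yl]but-2-enoate
Conditions: NaHCO3, toluene, 70 °C
Reagents that add atoms: none
Why: Thermal syn-elimination of the α-sulfinyl ketone (sulfoxide pyrolysis); the only β-hydrogen is on C-4 and C-3 epimerises by enolisation, so every stereoisomer of 13 can reach the syn arrangement, the activating group leaves, and the σ-bond made in step 7 becomes the enone double bond.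

Step 9
Reactants: 14 enone epoxide
Product: 15 3-iodo enone epoxide
Conditions: I2, DMAP (cat.), pyridine/CH2Cl2, 0 °C to rt
Reagents that add atoms: iodine, [I][I]
Why: Nucleophile-catalysed α-iodination of an enone (conjugate addition of the pyridine base, iodination of the enolate, E1cB loss of the base); C-3 is the only enone α-CH, and the side-chain enoate has no α-hydrogen.

Step 10
Reactants: 15 3-iodo enone epoxide; 16 (E)-hept-1-en-1-ylboronic acid
Product: 17 bis-TBS ether TMSE ester of the target
Conditions: PdCl2(PhCN)2 (5 mol %), AsPh3 (10 mol %), Ag2O, THF/H2O, rt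
Reagents that add atoms: none
Why: Suzuki–Miyaura coupling (oxidative addition of zerovalent palladium into the carbon–iodine bond, Ag2O-assisted transmetalation, reductive elimination) with retention of the E geometry of 16; these mild, room-temperature conditions should spare the epoxy ketone.

Step 11
Reactants: 17 bis-TBS ether TMSE ester of the target
Product: 18 target acid
Conditions: Bu4NF, AcOH, THF, 0 °C to rt
Reagents that add atoms: none
Why: Fluoride-induced cleavage of both silyl ethers and β-elimination of the silylethyl ester (loss of ethene), buffered with AcOH so that no free alkoxide sits next to the oxirane; no stereocentre is touched.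

**Compound list**

1 | tiglic acid, (E)-2-methylbut-2-enoic acid | C/C=C(\C)C(=O)O | starting material
2 | TMSE (E)-2-methylbut-2-enoate | C/C=C(\C)C(=O)OCC[Si](C)(C)C | intermediate
3 | TMSE (E)-4-bromo-2-methylbut-2-enoate | BrC/C=C(\C)C(=O)OCC[Si](C)(C)C | intermediate
4 | methyl phenyl sulfoxide (racemic) | CS(=O)c1ccccc1 | starting material
5 | ethyl chloroacetate | CCOC(=O)CCl | starting material
6 | 1-chloro-3-(phenylsulfinyl)propan-2-one (racemic at sulfur) | O=C(CCl)CS(=O)c1ccccc1 | intermediate
7 | TMSE (2E)-5-chloro-2-methyl-6-oxo-7-(phenylsulfinyl)hept-2-enoate (mixture at C-5 and sulfur) | O=C(CS(=O)c1ccccc1)C(Cl)C/C=C(\C)C(=O)OCC[Si](C)(C)C | intermediate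
8 | (tert-butyldimethylsilyloxy)acetaldehyde | O=CCO[Si](C)(C)C(C)(C)C | starting material
9 | (2S,3S)-3-hydroxy-2,4-bis(TBS-oxy)butanal | O=C[C@@H](O[Si](C)(C)C(C)(C)C)[C@@H](O)CO[Si](C)(C)C(C)(C)C | intermediate
10 | (2Z)-2,4-bis(TBS-oxy)but-2-enal | O=C/C(O[Si](C)(C)C(C)(C)C)=C/CO[Si](C)(C)C(C)(C)C | intermediate
11 | Michael adduct, TMSE (2E,8R)-5-chloro-2-methyl-6,10-dioxo-7-(phenylsulfinyl)-9-(TBS-oxy)-8-[(TBS-oxy)methyl]dec-2-enoate (mixture at C-5, C-7, C-9 and sulfur; not isolated) | c1ccccc1S(=O)C(C(=O)C(Cl)C/C=C(\C)C(=O)OCC[Si](C)(C)C)[C@H](CO[Si](C)(C)C(C)(C)C)C(O[Si](C)(C)C(C)(C)C)C=O | intermediate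
12 | chlorohydrin, TMSE (2E)-4-[(1S,2R,3R,4R)-1-chloro-2-hydroxy-6-oxo-5-(phenylsulfinyl)-3-(TBS-oxy)-4-[(TBS-oxy)methyl]cyclohexyl]-2-methylbut-2-enoate (mixture at C-5 of the ring and sulfur; not isolated) | C1(S(=O)c2ccccc2)[C@H](CO[Si](C)(C)C(C)(C)C)[C@@H](O[Si](C)(C)C(C)(C)C)[C@@H](O)[C@@](Cl)(C/C=C(\C)C(=O)OCC[Si](C)(C)C)C1=O | intermediate
13 | sulfinyl epoxy ketone, TMSE (2E)-2-methyl-4-[(1R,4R,5R,6R)-2-oxo-3-(phenylsulfinyl)-5-(TBS-oxy)-4-[(TBS-oxy)methyl]-7-oxabicyclo[4.1.0]heptan-1-yl]but-2-enoate (mixture at C-3 and sulfur) | C1(S(=O)c2ccccc2)[C@H](CO[Si](C)(C)C(C)(C)C)[C@@H](O[Si](C)(C)C(C)(C)C)[C@H]3O[C@@]3(C/C=C(\C)C(=O)OCC[Si](C)(C)C)C1=O | intermediate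
14 | enone epoxide, TMSE (2E)-2-methyl-4-[(1R,5R,6R)-2-oxo-5-(TBS-oxy)-4-[(TBS-oxy)methyl]-7-oxabicyclo[4.1.0]hept-3-en-1-yl]but-2-enoate | C1=C(CO[Si](C)(C)C(C)(C)C)[C@@H](O[Si](C)(C)C(C)(C)C)[C@H]2O[C@@]2(C/C=C(\C)C(=O)OCC[Si](C)(C)C)C1=O | intermediate
15 | 3-iodo enone epoxide, TMSE (2E)-4-[(1R,5R,6R)-3-iodo-2-oxo-5-(TBS-oxy)-4-[(TBS-oxy)methyl]-7-oxabicyclo[4.1.0]hept-3-en-1-yl]-2-methylbut-2-enoate | IC1=C(CO[Si](C)(C)C(C)(C)C)[C@@H](O[Si](C)(C)C(C)(C)C)[C@H]2O[C@@]2(C/C=C(\C)C(=O)OCC[Si](C)(C)C)C1=O | intermediate
16 | (E)-hept-1-en-1-ylboronic acid | CCCCC/C=C/B(O)O | starting material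
17 | TMSE (2E)-4-[(1R,5R,6R)-3-[(1E)-hept-1-en-1-yl]-2-oxo-5-(TBS-oxy)-4-[(TBS-oxy)methyl]-7-oxabicyclo[4.1.0]hept-3-en-1-yl]-2-methylbut-2-enoate | CCCCC/C=C/C1=C(CO[Si](C)(C)C(C)(C)C)[C@@H](O[Si](C)(C)C(C)(C)C)[C@H]2O[C@@]2(C/C=C(\C)C(=O)OCC[Si](C)(C)C)C1=O | intermediate
18 | (2E)-4-[(1R,5R,6R)-3-[(1E)-hept-1-en-1-yl]-5-hydroxy-4-(hydroxymethyl)-2-oxo-7-oxabicyclo[4.1.0]hept-3-en-1-yl]-2-methylbut-2-enoic acid | CCCCC/C=C/C1=C(CO)[C@@H](O)[C@H]2O[C@@]2(C/C=C(\C)C(=O)O)C1=O | target

Total step count: 11. Longest linear sequence: 8 steps (1, 2, 4, 7, 8, 9, 10, 11).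

**Steps most likely to fail**

Step 7 (carries the label). What may go wrong: incomplete discrimination of the two faces of the α-branched iminium ion, N-alkylation of the catalyst by the α-chloro ketone, or leakage of material through the chair with cis C-4/C-5 substituents; each lowers the stereochemical purity of 13. The fallback uses known reactions only and replaces catalysis by a stoichiometric sulfinyl auxiliary with separation of diastereomers. It sets out from 5, 3 and 10. Commercial (R)-methyl p-tolyl sulfoxide is lithiated with LiN(iPr)2 and acylated with 5 to (R)-1-chloro-3-(p-tolylsulfinyl)propan-2-one F1. Its dianion is alkylated with 3 as in step 4 to the p-tolylsulfinyl analogue of 7 F2. DBU-catalysed conjugate addition of F2 to 10 gives the Michael adduct F3 as a mixture at carbon. K2CO3 in DMF then performs the intramolecular Darzens condensation and gives two series of epoxy ketones, the (1R,4R,5R,6R) epoxy ketone F4 and its ring-enantiomeric diastereomer F5. Because sulfur is homochiral these are diastereomers and are separated by chromatography or crystallisation. Pyrolysis of F4 (NaHCO3, toluene, 70 °C) comes back to the route at 14.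

Step 4. What may go wrong: self-condensation or intramolecular chloride displacement in the chloro-substituted dianion, and alkylation at oxygen or at the sulfinyl-bearing carbon. The fallback sets out from 3. The lithium enolate of methyl chloroacetate (LiN(SiMe3)2, THF, −78 °C) is alkylated with 3 to the α-chloro diester F6. Lithiated 4 (LiN(iPr)2, 2 equiv) is then acylated at the saturated methyl ester of F6, the conjugated α-branched silylethyl ester being far less electrophilic. This comes back to the route at 7.

Step 11. What may go wrong: an alkoxide or carboxylate generated by fluoride attacks the neighbouring oxirane (epoxide migration) or triggers retro-aldol cleavage before it is protonated. The fallback sets out from 17. Both silyl ethers are removed under acidic conditions (HF·pyridine, THF, 0 °C) to the diol silylethyl ester F7. The silylethyl ester is then cleaved by acidolysis (CF3CO2H, CH2Cl2, 0 °C), a β-silyl cation fragmentation that involves no basic species. This comes back to the route at 18.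

**Further compounds**

F1 | step 7 | (R)-1-chloro-3-(p-tolylsulfinyl)propan-2-one | Cc1ccc(cc1)[S@](=O)CC(=O)CCl
F2 | step 7 | TMSE (2E)-5-chloro-2-methyl-6-oxo-7-[(R)-p-tolylsulfinyl]hept-2-enoate | Cc1ccc(cc1)[S@](=O)CC(=O)C(Cl)C/C=C(\C)C(=O)OCC[Si](C)(C)C
F3 | step 7 | Michael adduct of F2 and 10 (R at sulfur, mixture at carbon) | Cc1ccc(cc1)[S@](=O)C(C(=O)C(Cl)C/C=C(\C)C(=O)OCC[Si](C)(C)C)C(CO[Si](C)(C)C(C)(C)C)C(O[Si](C)(C)C(C)(C)C)C=O
F4 | step 7 | p-tolylsulfinyl analogue of 13, (R) at sulfur, ring (1R,4R,5R,6R) | Cc1ccc(cc1)[S@](=O)C2[C@H](CO[Si](C)(C)C(C)(C)C)[C@@H](O[Si](C)(C)C(C)(C)C)[C@H]3O[C@@]3(C/C=C(\C)C(=O)OCC[Si](C)(C)C)C2=O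
F5 | step 7 | diastereomer of F4, (R) at sulfur, ring (1S,4S,5S,6S) | Cc1ccc(cc1)[S@](=O)C2[C@@H](CO[Si](C)(C)C(C)(C)C)[C@H](O[Si](C)(C)C(C)(C)C)[C@@H]3O[C@]3(C/C=C(\C)C(=O)OCC[Si](C)(C)C)C2=O
F6 | step 4 | 1-methyl 6-TMSE (4E)-2-chloro-5-methylhex-4-enedioate | COC(=O)C(Cl)C/C=C(\C)C(=O)OCC[Si](C)(C)C
F7 | step 11 | TMSE (2E)-4-[(1R,5R,6R)-3-[(1E)-hept-1-en-1-yl]-5-hydroxy-4-(hydroxymethyl)-2-oxo-7-oxabicyclo[4.1.0]hept-3-en-1-yl]-2-methylbut-2-enoate | CCCCC/C=C/C1=C(CO)[C@@H](O)[C@H]2O[C@@]2(C/C=C(\C)C(=O)OCC[Si](C)(C)C)C1=O
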